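**Retrosynthetic overview**

1. Locants used throughout: C1 is the bridgehead next to the quaternary C8, C3 carries the acyl group, C5 is the other bridgehead, C7 carries prenyl, C9 is the bridging ketone. Ring A is C1–C5 plus C9 (the phloroglucinol ring); ring B is C5–C6–C7–C8–C1–C9.
2. Target 13 ⇒ diene 10 (7-methylidene, 8-vinyl). Both side chains come last from one double hydroboration/B-alkyl Suzuki coupling; H is delivered to C7 from the exo face, so prenyl ends endo.
3. 10 ⇒ aromatic 8. Ring B is closed in the key step: C1 of the phloroglucinol attacks the tertiary end (C8) of a π-allylpalladium, which breaks aromaticity and sets C1, C5 and C8. A silyl group on the C7 alkylidene, removed afterwards, blocks the vinylogous allyl terminus.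
4. 8 ⇒ phlorisobutyrophenone 3 (from phloroglucinol) + allylic carbonate 7 (C5–C6 bond); 7 comes from a C6 enynol by silylformylation.
5. Ring order: ring A is bought as the arene; ring B is formed once, in step 5.

Assumption: the (R,R)-ligand in step 5 is taken to lead to the (1S,5S,8R) series; the product sense follows the ligand, so its enantiomer is used if the opposite sense is found.

**Route**

Step 1
Reactants: 1 phloroglucinol (benzene-1,3,5-triol); 2 isobutyryl chloride (2-methylpropanoyl chloride)
Product: 3 phlorisobutyrophenone [2-methyl-1-(2,4,6-trihydroxyphenyl)propan-1-one]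
Conditions: AlCl3 (3.5 equiv), PhNO2, 70 °C; aq. HCl work-up
Reagents that add atoms: none
Why: Friedel–Crafts C-acylation of the symmetric triol stops at the mono-ketone because the chelated acyl group deactivates the ring; no stereocentre is formed.

Step 2
Reactants: 4 3-methylpent-1-en-4-yn-3-ol (racemic)
Product: 6 (2E)-2-{[benzyl(dimethyl)silyl]methylidene}-3-methylpent-4-ene-1,3-diol, via silyl enal 5 (not isolated)
Conditions: BnMe2SiH (1.1 equiv), CO (20 atm), Rh4(CO)12 (0.5 mol%), toluene, 80 °C; then NaBH4, CeCl3·7H2O, MeOH, −20 °C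
Reagents that add atoms: benzyl(dimethyl)silane, C[SiH](C)Cc1ccccc1; carbon monoxide, [C-]#[O+]
Why: Rhodium-catalysed silylformylation adds Si and CHO syn across the terminal alkyne (silicon at the terminus, formyl at the internal carbon, alkyne faster than the vinyl group) and Luche 1,2-reduction gives the allylic alcohol; the carbinol centre stays racemic because it is erased in step 5.

Step 3
Reactants: 6 silyl diol
Product: 7 [(2E)-3-[benzyl(dimethyl)silyl]-2-(2-hydroxybut-3-en-2-yl)prop-2-en-1-yl] methyl carbonate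
Conditions: ClCO2Me (1.05 equiv), pyridine, CH2Cl2, −20 to 0 °C
Reagents that add atoms: methyl chloroformate, COC(Cl)=O
Why: Chemoselective acylation: the unhindered primary allylic hydroxyl reacts far faster than the tertiary doubly allylic one, which differentiates the two ends for the two palladium steps.

Step 4
Reactants: 3 phlorisobutyrophenone (1.5 equiv); 7 allylic carbonate
Product: 8 1-{3-[(2E)-3-[benzyl(dimethyl)silyl]-2-(2-hydroxybut-3-en-2-yl)prop-2-en-1-yl]-2,4,6-trihydroxyphenyl}-2-methylpropan-1-one
Conditions: Pd(PPh3)4 (2 mol%), THF, rt to 40 °C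
Reagents that add atoms: none
Why: Tsuji–Trost C-allylation: the carbonate ionises to a π-allylpalladium plus methoxide, the acylphloroglucinolate attacks the CH2 terminus remote from silicon, O-allyl ethers re-ionise so the C-allyl product accumulates, and the unactivated tertiary alcohol is untouched.

Step 5
Reactants: 8 C-allylated acylphloroglucinol
Product: 9 (1S,5S,8R)-7-{(E)-[benzyl(dimethyl)silyl]methylidene}-8-ethenyl-2-hydroxy-8-methyl-3-(2-methylpropanoyl)bicyclo[3.3.1]non-2-ene-4,9-dione
Conditions: Pd2(dba)3·CHCl3 (2.5 mol%), (R,R)-DACH-phenyl Trost ligand (7.5 mol%), BEt3 (1.2 equiv), THF (0.02 M), 40 °C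
Reagents that add atoms: none
Why: Proposed new method: BEt3 turns the tertiary doubly allylic hydroxyl into a leaving group and zerovalent palladium ionises it to a π-allyl whose silyl-bearing terminus is shut off (nucleophiles add remote from silicon) and whose CH2 terminus would need an eight-membered ring, so the C1 enolate carbon of the C5-protonated keto tautomer of the phloroglucinol closes ring B at the tertiary terminus C8 anti to palladium and the two new bridgeheads can no longer re-aromatise; O-cyclised chromans are tertiary allyl aryl ethers that re-ionise; the ligand selects the π-allyl face (faces exchange by π–σ–π at the CH2 end) and so fixes C8, and the bulky allylpalladium arm sits pseudo-axial on the forming ring to avoid 1,3-allylic strain with the C7 alkylidene, which pairs this C8 with the 1S,5S bridgeheads (vinyl axial, methyl equatorial); the closest known reactions are the palladium-catalysed dearomative conjunctive allylic annulation of acylphloroglucinols and borane-promoted dearomative Trost allylations with allyl alcohols.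

Step 6
Reactants: 9 bicyclic vinylsilane
Product: 10 (1S,5S,8R)-8-ethenyl-2-hydroxy-8-methyl-7-methylidene-3-(2-methylpropanoyl)bicyclo[3.3.1]non-2-ene-4,9-dione
Conditions: Bu4NF·3H2O (3 equiv), THF, 0 °C to rt
Reagents that add atoms: none
Why: Fluoride-triggered protodesilylation of a benzyldimethylsilyl alkene replaces Si by H without acid, so the enol/alkene array and the three stereocentres are untouched.

Step 7
Reactants: 10 bicyclic diene; 11 1-bromo-2-methylprop-1-ene (4 equiv)
Product: 13 (1S,5S,7R,8S)-2-hydroxy-8-methyl-7-(3-methylbut-2-en-1-yl)-8-(4-methylpent-3-en-1-yl)-3-(2-methylpropanoyl)bicyclo[3.3.1]non-2-ene-4,9-dione, via tris-borane adduct 12 (not isolated)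
Conditions: 9-BBN (3.5 equiv), THF, 0 °C to rt; then 11, Pd(dppf)Cl2 (10 mol%), AsPh3 (10 mol%), Cs2CO3 (4 equiv), DMF/H2O, rt to 45 °C; aq. citric acid work-up
Reagents that add atoms: none
Why: Anti-Markovnikov hydroboration of the vinyl and the 1,1-disubstituted alkene (the acidic enol is masked as its O–B borinate) followed by double B-alkyl Suzuki–Miyaura coupling builds homoprenyl at C8 and prenyl at C7; 9-BBN can reach the exocyclic alkene only from the exo face because the endo face is covered by C3 of ring A, so H ends exo and the CH2B arm, hence prenyl, ends endo (7R).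

**Compound list**

1 | phloroglucinol (benzene-1,3,5-triol) | Oc1cc(O)cc(O)c1 | starting material
2 | isobutyryl chloride (2-methylpropanoyl chloride) | CC(C)C(Cl)=O | starting material
3 | phlorisobutyrophenone, 2-methyl-1-(2,4,6-trihydroxyphenyl)propan-1-one | CC(C)C(=O)c1c(O)cc(O)cc1O | intermediate
4 | 3-methylpent-1-en-4-yn-3-ol (racemic) | C=CC(C)(O)C#C | starting material
5 | (2Z)-3-[benzyl(dimethyl)silyl]-2-(2-hydroxybut-3-en-2-yl)prop-2-enal (racemic; Si cis to CHO) | C[Si](C)(Cc1ccccc1)/C=C(\C=O)C(C)(O)C=C | intermediate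
6 | (2E)-2-{[benzyl(dimethyl)silyl]methylidene}-3-methylpent-4-ene-1,3-diol (racemic; Si cis to CH2OH) | C[Si](C)(Cc1ccccc1)/C=C(\CO)C(C)(O)C=C | intermediate
7 | [(2E)-3-[benzyl(dimethyl)silyl]-2-(2-hydroxybut-3-en-2-yl)prop-2-en-1-yl] methyl carbonate (racemic) | C[Si](C)(Cc1ccccc1)/C=C(\COC(=O)OC)C(C)(O)C=C | intermediate
8 | 1-{3-[(2E)-3-[benzyl(dimethyl)silyl]-2-(2-hydroxybut-3-en-2-yl)prop-2-en-1-yl]-2,4,6-trihydroxyphenyl}-2-methylpropan-1-one (racemic) | C[Si](C)(Cc1ccccc1)/C=C(\Cc1c(O)cc(O)c(C(=O)C(C)C)c1O)C(C)(O)C=C | intermediate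
9 | (1S,5S,8R)-7-{(E)-[benzyl(dimethyl)silyl]methylidene}-8-ethenyl-2-hydroxy-8-methyl-3-(2-methylpropanoyl)bicyclo[3.3.1]non-2-ene-4,9-dione | C=C[C@@]1(C)/C(=C/[Si](C)(C)Cc3ccccc3)C[C@@H]2C(=O)C(C(=O)C(C)C)=C(O)[C@H]1C2=O | intermediate
10 | (1S,5S,8R)-8-ethenyl-2-hydroxy-8-methyl-7-methylidene-3-(2-methylpropanoyl)bicyclo[3.3.1]non-2-ene-4,9-dione | C=C[C@@]1(C)C(=C)C[C@@H]2C(=O)C(C(=O)C(C)C)=C(O)[C@H]1C2=O | intermediate
11 | 1-bromo-2-methylprop-1-ene | CC(C)=CBr | starting material
12 | tris-borane adduct: C7–CH2–B(9-BBN) endo, C8–CH2CH2–B(9-BBN), enol O–B(9-BBN); ring stereocentres arranged as in 13 | B3(C4CCCC3CCC4)CC[C@@]1(C)[C@H](CB5C6CCCC5CCC6)C[C@@H]2C(=O)C(C(=O)C(C)C)=C(OB7C8CCCC7CCC8)[C@H]1C2=O | intermediate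
13 | (1S,5S,7R,8S)-2-hydroxy-8-methyl-7-(3-methylbut-2-en-1-yl)-8-(4-methylpent-3-en-1-yl)-3-(2-methylpropanoyl)bicyclo[3.3.1]non-2-ene-4,9-dione (CNP0285183.2) | CC(C)=CCC[C@@]1(C)[C@H](CC=C(C)C)C[C@@H]2C(=O)C(C(=O)C(C)C)=C(O)[C@H]1C2=O | target

**Step count and risks**

Total steps: 7. Longest linear sequence: 6 (steps 2 to 7, from enynol 4); the arene branch is 5 (steps 1, 4 to 7).

Most likely to fail, in this order:

Step 5. The ring closure needs the scarce C5-protonated keto tautomer, attack at a fully substituted π-allyl terminus, and both ligand and allylic-strain control; retro-allylation to the isomeric skeleton or β-hydride loss could win. The fallback forms the C1–C8 bond by a [3,3] shift and uses the π-allyl only at a primary carbon; it sets out from 3 and comes back to the route at 13. 6-Methylhept-5-en-2-one and diethyl malonate are condensed (TiCl4, pyridine) to diethyl 2-(6-methylhept-5-en-2-ylidene)propanedioate F1, which i-Bu2AlH reduces to 2-(6-methylhept-5-en-2-ylidene)propane-1,3-diol F2. Mitsunobu etherification (PPh3, DIAD) of the most acidic 4-OH of 3 with excess F2 gives the aryl allyl ether 1-(2,6-dihydroxy-4-{[2-(hydroxymethyl)-3,7-dimethylocta-2,6-dien-1-yl]oxy}phenyl)-2-methylpropan-1-one F3 as an E/Z mixture. Aromatic Claisen rearrangement (PhNEt2, 150 °C) carries the tetrasubstituted carbon onto the ring and gives racemic 1-{2,4,6-trihydroxy-3-[2-(hydroxymethyl)-3,7-dimethylocta-1,6-dien-3-yl]phenyl}-2-methylpropan-1-one F4. The Pd2(dba)3·CHCl3/Trost ligand/BEt3 system of step 5 then closes ring B through a CH2 terminus of the 2-substituted π-allyl to (1S,5S,8R)-2-hydroxy-8-methyl-7-methylidene-8-(4-methylpent-3-en-1-yl)-3-(2-methylpropanoyl)bicyclo[3.3.1]non-2-ene-4,9-dione F5, separated from its C8 epimer. Because C8 is racemic after the Claisen step and the ligand fixes only the bridgeheads, at most half of the material is F5. One hydroboration/Suzuki coupling of F5 with 11 under the step 7 conditions gives 13.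

Step 7. 9-BBN may reduce the C9 ketone in competition with hydroboration, and the double coupling runs on a free trione. The fallback is a redox relay that sets out from 10 and comes back at 13: 9-BBN is used in larger excess (5 equiv, 40 °C) so that C9 is reduced on purpose, the double coupling with 11 is run as before to give the C9 carbinol of 13, 2,9-dihydroxy-8-methyl-7-(3-methylbut-2-en-1-yl)-8-(4-methylpent-3-en-1-yl)-3-(2-methylpropanoyl)bicyclo[3.3.1]non-2-en-4-one F6 (either C9 epimer), and Dess–Martin periodinane (CH2Cl2, NaHCO3) oxidises it back to 13.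

Step 4. Mono-C-allylation may be eroded by bis-allylation or slow ionisation of the hindered silyl-substituted allyl carbonate. The fallback replaces π-allyl chemistry by direct SN2 C-alkylation of the phenolate; it sets out from 6 and 3 and comes back at 8. Appel bromination (CBr4, PPh3, CH2Cl2, 0 °C) of the primary hydroxyl of 6 gives (4Z)-5-[benzyl(dimethyl)silyl]-4-(bromomethyl)-3-methylpenta-1,4-dien-3-ol F7, which alkylates 3 at carbon in cold aqueous KOH, where hydrogen-bonded phenolate oxygens favour C-alkylation, to give 8.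

**Further compounds**

F1 | step 5 | diethyl 2-(6-methylhept-5-en-2-ylidene)propanedioate | CCOC(=O)C(C(=O)OCC)=C(C)CCC=C(C)C
F2 | step 5 | 2-(6-methylhept-5-en-2-ylidene)propane-1,3-diol | OCC(CO)=C(C)CCC=C(C)C
F3 | step 5 | 1-(2,6-dihydroxy-4-{[2-(hydroxymethyl)-3,7-dimethylocta-2,6-dien-1-yl]oxy}phenyl)-2-methylpropan-1-one (E/Z mixture) | CC(C)C(=O)c1c(O)cc(OCC(CO)=C(C)CCC=C(C)C)cc1O
F4 | step 5 | 1-{2,4,6-trihydroxy-3-[2-(hydroxymethyl)-3,7-dimethylocta-1,6-dien-3-yl]phenyl}-2-methylpropan-1-one (racemic) | CC(C)C(=O)c1c(O)cc(O)c(C(C)(CCC=C(C)C)C(=C)CO)c1O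
F5 | step 5 | (1S,5S,8R)-2-hydroxy-8-methyl-7-methylidene-8-(4-methylpent-3-en-1-yl)-3-(2-methylpropanoyl)bicyclo[3.3.1]non-2-ene-4,9-dione | CC(C)=CCC[C@@]1(C)C(=C)C[C@@H]2C(=O)C(C(=O)C(C)C)=C(O)[C@H]1C2=O
F6 | step 7 | 2,9-dihydroxy-8-methyl-7-(3-methylbut-2-en-1-yl)-8-(4-methylpent-3-en-1-yl)-3-(2-methylpropanoyl)bicyclo[3.3.1]non-2-en-4-one (C1, C5, C7, C8 arranged as in 13; C9 epimer mixture) | CC(C)=CCC[C@@]1(C)[C@H](CC=C(C)C)C[C@@H]2C(=O)C(C(=O)C(C)C)=C(O)[C@H]1C2O
F7 | step 4 | (4Z)-5-[benzyl(dimethyl)silyl]-4-(bromomethyl)-3-methylpenta-1,4-dien-3-ol (racemic) | C[Si](C)(Cc1ccccc1)/C=C(\CBr)C(C)(O)C=C
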